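**Assumption:** the target SMILES has no stereocentre and no stereogenic double bond, so the compound is achiral and no enantiocontrol is needed. The transient stereo-elements in 8, 12 and 13 are erased on the way to the target.

## Retrosynthetic overview
1. The pyrone is built last rather than coupled on. Cutting pyrone C3–C4 and O1–C2 gives a tricyclic dihydrocoumarin (its benzylic CH2, α-CH2 and C=O become the bridge CH2, pyrone C3 and C2) plus methylketene dimer (pyrone C4–C6, Me, Et, ring O). The usual pyrone + CH2O/Eschenmoser salt + acylphloroglucinol coupling is avoided.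
2. The dimethylpyran ring comes from prenal by Knoevenagel/oxa-6π on 8-isobutyryl-5,7-dihydroxychroman-2-one. The lactone masks one O ortho to the acyl and chelation masks the other, so closure goes to the O para to the acyl.
3. The acyl-dihydrocoumarin comes from C8 Friedel–Crafts acylation of 5,7-dihydroxycoumarin, then hydrogenation. The coumarin comes from phloroglucinol and ethyl propiolate.
4. Methylketene dimer comes from propionyl chloride.
5. Ring order: δ-lactone (coumarin) ring, then 2,2-dimethylpyran ring, then 2-pyrone ring, which closes as the first lactone ring opens.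

## Route

**Step 1**
Reactants: 1 phloroglucinol (benzene-1,3,5-triol); 2 ethyl propiolate
Product: 3 5,7-dihydroxycoumarin (5,7-dihydroxy-2H-chromen-2-one)
Conditions: ZnCl2, dioxane (or neat), 100 °C; then 1 M HCl
Reagents that add atoms: ethyl propiolate (2), C#CC(=O)OCC
Why: Pechmann-type hydroarylation of the propiolate by the very electron-rich arene, followed by lactonisation, gives the 4-unsubstituted coumarin, and the threefold symmetry of 1 allows only one product.

**Step 2**
Reactants: 3 5,7-dihydroxycoumarin; 4 isobutyryl chloride (2-methylpropanoyl chloride)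
Product: 5 5,7-dihydroxy-8-(2-methylpropanoyl)-2H-chromen-2-one
Conditions: AlCl3 (4 equiv), PhNO2–ClCH2CH2Cl, 70 °C; then ice/HCl
Reagents that add atoms: isobutyryl chloride (4), CC(C)C(=O)Cl
Why: Friedel–Crafts acylation goes to C8 (ortho to O7, para to O5), which is the more nucleophilic carbon of 5,7-dihydroxycoumarins as exploited in calanolide-type pyranocoumarin work, and the product is stabilised by the 7-OH···O=C chelate; any minor 6-acyl isomer is removed by chromatography.

**Step 3**
Reactants: 5 5,7-dihydroxy-8-(2-methylpropanoyl)-2H-chromen-2-one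
Product: 6 5,7-dihydroxy-8-(2-methylpropanoyl)-3,4-dihydro-2H-chromen-2-one
Conditions: H2 (1–3 atm), 10% Pd/C, EtOAc–THF, rt (no alcohol solvent)
Reagents that add atoms: none
Why: Heterogeneous catalytic hydrogenation saturates the unhindered enoate C3=C4 bond while the chelated aryl ketone survives neutral conditions, and doing it before the chromene alkene exists removes any chemoselectivity problem.

**Step 4**
Reactants: 6 5,7-dihydroxy-8-(2-methylpropanoyl)-3,4-dihydro-2H-chromen-2-one; 7 3-methylbut-2-enal (prenal)
Product: 9 5-hydroxy-2,2-dimethyl-6-(2-methylpropanoyl)-9,10-dihydro-2H,8H-pyrano[2,3-f]chromen-8-one, via o-quinone methide 8 (not isolated)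
Conditions: prenal (2 equiv), ethylenediamine diacetate (20 mol %), toluene, reflux, Dean–Stark
Reagents that add atoms: 3-methylbut-2-enal (7), CC(C)=CC=O
Why: Iminium-catalysed Knoevenagel-type condensation at C6 (the only free aromatic CH) gives 8, which closes by oxa-6π electrocyclisation through O5, because O7 is locked in the hydrogen bond to the acyl group and the third oxygen is masked as the lactone, so the chromene oxygen ends para to the acyl.

**Step 5**
Reactants: 10 propionyl chloride (2 equiv per product)
Product: 12 (Z)-4-ethylidene-3-methyloxetan-2-one (methylketene dimer, racemic), via methylketene 11 (not isolated)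
Conditions: Et3N (1.05 equiv), Et2O, 0 °C to rt; filter; distil under reduced pressure
Reagents that add atoms: none
Why: Dehydrochlorination gives methylketene, which undergoes the classical amine-promoted head-to-tail [2+2] ketene dimerisation to the β-lactone, and its stereocentre and alkene geometry do not matter because both are erased in step 6.

**Step 6**
Reactants: 9 5-hydroxy-2,2-dimethyl-6-(2-methylpropanoyl)-9,10-dihydro-2H,8H-pyrano[2,3-f]chromen-8-one; 12 methylketene dimer
Product: 14 3-{[5,7-dihydroxy-2,2-dimethyl-6-(2-methylpropanoyl)-2H-chromen-8-yl]methyl}-6-ethyl-4-hydroxy-5-methyl-2H-pyran-2-one (target), via tricarbonyl lactone 13 (not isolated)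
Conditions: LiHMDS (3.2 equiv), THF, −78 °C; 12 (1.5 equiv), −78 °C to rt; then 1 M HCl
Reagents that add atoms: methylketene dimer (12), C/C=C1\OC(=O)C1C
Why: Proposed new method: the lithium enolate of aryl lactone 9 should C-acylate at the strained acyl carbon of β-lactone 12 (a crossed Claisen condensation, whose closest known types are the opening of ketene-dimer β-lactones by lithium amides to give enolates and the C-acetoacetylation of carbanions by diketene en route to 4-hydroxy-2-pyrones), the released ketone enolate equilibrates to the 3,5-dioxo aryl ester 13, and its C6 enolate oxygen then displaces the tethered, acyl-stabilised phenoxide (the known base-induced lactonisation of 3,5-dioxo esters, here on an activated aryl ester), the cascade being driven by β-lactone strain release and formation of the pyronate (pKa about 5), with both sp3 centres of 13 becoming sp2 so that no stereocentre remains.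

## Compound list
1 | phloroglucinol | Oc1cc(O)cc(O)c1 | starting material
2 | ethyl propiolate | C#CC(=O)OCC | starting material
3 | 5,7-dihydroxycoumarin | O=c1ccc2c(O)cc(O)cc2o1 | intermediate
4 | isobutyryl chloride | CC(C)C(=O)Cl | starting material
5 | 5,7-dihydroxy-8-(2-methylpropanoyl)-2H-chromen-2-one | CC(C)C(=O)c1c(O)cc(O)c2ccc(=O)oc12 | intermediate
6 | 5,7-dihydroxy-8-(2-methylpropanoyl)-3,4-dihydro-2H-chromen-2-one | CC(C)C(=O)c1c(O)cc(O)c2CCC(=O)Oc12 | intermediate
7 | 3-methylbut-2-enal (prenal) | CC(C)=CC=O | starting material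
8 | 7-hydroxy-6-(3-methylbut-2-en-1-ylidene)-8-(2-methylpropanoyl)-3,4-dihydro-2H-chromene-2,5(6H)-dione (o-quinone methide, exocyclic geometry undefined) | O=C1CCC2=C(O1)C(C(=O)C(C)C)=C(O)C(=CC=C(C)C)C2=O | intermediate (not isolated)
9 | 5-hydroxy-2,2-dimethyl-6-(2-methylpropanoyl)-9,10-dihydro-2H,8H-pyrano[2,3-f]chromen-8-one | CC(C)C(=O)c1c(O)c2C=CC(C)(C)Oc2c2CCC(=O)Oc12 | intermediate
10 | propionyl chloride | CCC(=O)Cl | starting material
11 | methylketene | CC=C=O | intermediate (not isolated)
12 | (Z)-4-ethylidene-3-methyloxetan-2-one (racemic) | C/C=C1\OC(=O)C1C | intermediate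
13 | 5-hydroxy-2,2-dimethyl-9-(2-methyl-3-oxopentanoyl)-6-(2-methylpropanoyl)-9,10-dihydro-2H,8H-pyrano[2,3-f]chromen-8-one (epimer/enolate mixture) | CCC(=O)C(C)C(=O)C1Cc2c(OC1=O)c(C(=O)C(C)C)c(O)c1C=CC(C)(C)Oc21 | intermediate (not isolated)
14 | 3-{[5,7-dihydroxy-2,2-dimethyl-6-(2-methylpropanoyl)-2H-chromen-8-yl]methyl}-6-ethyl-4-hydroxy-5-methyl-2H-pyran-2-one (achiral) | CCc1oc(=O)c(Cc2c(O)c(C(=O)C(C)C)c(O)c3c2OC(C)(C)C=C3)c(O)c1C | target

## Step count
- Total step count: 6.
- Longest linear sequence: 5 (steps 1, 2, 3, 4, 6). Step 5 is a one-step side branch.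

## Three steps most likely to fail

**Step 6.** The risks are self-Claisen or ketene extrusion from the aryl-ester enolate, O-acylation, and proton quench of the enolate by the product. The fallback sets out from 9 and comes back at 13, and so reaches 14. It builds the C6 unit by two successive propionylations instead of one ketene-dimer transfer. The lithium enolate of 9 (LiHMDS, THF, −78 °C) is C-acylated with propionyl chloride 10 to give 5-hydroxy-2,2-dimethyl-6-(2-methylpropanoyl)-9-propanoyl-9,10-dihydro-2H,8H-pyrano[2,3-f]chromen-8-one F1. LDA (3.3 equiv) then forms the phenoxide/β-keto-lactone γ-dianion (Harris/Huckin–Weiler type). This is acylated at the propanoyl CH2 with N-methoxy-N-methylpropanamide to give 13, which lactonises to 14 on warming or with DBU.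

**Step 2.** The risk is C8 versus C6 acylation and over-acylation. The fallback sets out from 1 (with 4) and comes back at 9, and it fixes the regiochemistry by symmetry instead of by arene electronics.
- Friedel–Crafts acylation of 1 with 4 (AlCl3) gives 2-methyl-1-(2,4,6-trihydroxyphenyl)propan-1-one F2.
- Its only non-chelated OH (para to the acyl) is etherified with 3-chloro-3-methylbut-1-yne (DBU, cat. CuCl2, MeCN, 0 °C) to give 1-{2,6-dihydroxy-4-[(2-methylbut-3-yn-2-yl)oxy]phenyl}-2-methylpropan-1-one F3.
- Heating in o-xylene at 140 °C (propargyl Claisen/[1,5]-H shift/oxa-6π, two equivalent ortho carbons) gives 1-(5,7-dihydroxy-2,2-dimethyl-2H-chromen-6-yl)-2-methylpropan-1-one F4.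
- A Yonemitsu-type three-component condensation with paraformaldehyde and Meldrum's acid (cat. proline, MeCN) at the only free carbon, C8, gives 5-{[5,7-dihydroxy-2,2-dimethyl-6-(2-methylpropanoyl)-2H-chromen-8-yl]methyl}-2,2-dimethyl-1,3-dioxane-4,6-dione F5.
- Heating F5 in pyridine–toluene at 100 °C makes the neighbouring 7-OH lactonise, with decarboxylation, to give 9.

**Step 4.** The risks are closure onto O7, or amine/water damage to the aryl lactone. The fallback sets out from 6 and comes back at 8, and so reaches 9. The ring oxygen is fixed by O-alkylation before any C–C bond is made. The non-chelated 5-OH of 6 is etherified with 3-chloro-3-methylbut-1-yne (DBU, cat. CuCl2, MeCN, 0 °C) to give 7-hydroxy-5-[(2-methylbut-3-yn-2-yl)oxy]-8-(2-methylpropanoyl)-3,4-dihydro-2H-chromen-2-one F6. Heating in o-xylene at 140 °C brings about the aromatic propargyl Claisen rearrangement to C6 (the other ortho carbon is blocked). A [1,5]-H shift then gives 8, which electrocyclises to 9.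

## Further compounds
F1 | step 6 | 5-hydroxy-2,2-dimethyl-6-(2-methylpropanoyl)-9-propanoyl-9,10-dihydro-2H,8H-pyrano[2,3-f]chromen-8-one | CCC(=O)C1Cc2c(OC1=O)c(C(=O)C(C)C)c(O)c1C=CC(C)(C)Oc21
F2 | step 2 | 2-methyl-1-(2,4,6-trihydroxyphenyl)propan-1-one | CC(C)C(=O)c1c(O)cc(O)cc1O
F3 | step 2 | 1-{2,6-dihydroxy-4-[(2-methylbut-3-yn-2-yl)oxy]phenyl}-2-methylpropan-1-one | CC(C)C(=O)c1c(O)cc(OC(C)(C)C#C)cc1O
F4 | step 2 | 1-(5,7-dihydroxy-2,2-dimethyl-2H-chromen-6-yl)-2-methylpropan-1-one | CC(C)C(=O)c1c(O)cc2OC(C)(C)C=Cc2c1O
F5 | step 2 | 5-{[5,7-dihydroxy-2,2-dimethyl-6-(2-methylpropanoyl)-2H-chromen-8-yl]methyl}-2,2-dimethyl-1,3-dioxane-4,6-dione | CC(C)C(=O)c1c(O)c(CC2C(=O)OC(C)(C)OC2=O)c2OC(C)(C)C=Cc2c1O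
F6 | step 4 | 7-hydroxy-5-[(2-methylbut-3-yn-2-yl)oxy]-8-(2-methylpropanoyl)-3,4-dihydro-2H-chromen-2-one | CC(C)C(=O)c1c(O)cc(OC(C)(C)C#C)c2CCC(=O)Oc12
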